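Count the acid before you ask where the nucleophile sits.

all flasks: gas 170 mM (held)

| run | electrophile | free base | remark | time |
|---|---|---|---|---|
| north | 0.59 M | 0.32 M | run made earlier |  |
| west | 0.59 M | 0.49 M | run made earlier |  |
| south-west | 1.2 M | 0.649 M | run made earlier |  |
| flask | 0.59 M | 0.649 M |  | 40 h |

- north (time / h: electrophile / %, product / %): 3.00: 98.5, 3.6; 6.00: 92.5, 4.0; 10.0: 88.6, 7.3; 15.0: 82.4, 11.5; 20.0: 75.8, 15.3; 25.0: 70.6, 17.7
- west (time / h: electrophile / %, product / %): 1.33: 99.1, 1.0; 4.00: 95.4, 2.3; 6.00: 92.8, 2.6; 10.0: 84.7, 6.2; 15.0: 80.8, 11.9; 20.0: 76.5, 15.3; 25.0: 70.0, 19.1
- south-west (time / h: electrophile / %, product / %): 2.00: 98.2, 2.3; 4.00: 95.5, 3.5; 6.00: 92.5, 4.5; 12.0: 84.4, 8.7; 25.0: 69.9, 17.4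

(standard deviation of a reading: 1 percentage point)

- percentages count the electrophile that a species holds: one idle adduct counts as two
- product is meant together with its idle adduct
- at the start none of nucleophile is dissolved
- what may be going on: electrophile + nucleophile -> acid set free + product; nucleophile + acid set free <-> protonated nucleophile; acid set free + free base <-> salt of the base; electrophile + product <-> idle adduct; gas <-> nucleophile; 2 free base -> homo dimer
- what has gone from electrophile into another species counts as reacted, even if it can come back
- the earlier runs do not show how much of nucleophile is bound; that part of a forecast is a guess
- in an amount of product, one idle adduct counts as one product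

* part of the electrophile that has reacted at 40 h
* share of the unused nucleophile that is free and not bound as protonated nucleophile, at 40 h

The gas is held at 170 mM, so take [nucleophile] as staying near that value, which makes product form pseudo-first-order in electrophile. But each product sets one acid free, so the acid in all its forms equals the product, with each idle adduct counted as one.

The north run, charged like the flask in electrophile, shows 17.7% of product at 25.0 h. The west run, with more free base, shows 19.1% at the same time, a gap of 1.4 percentage points against a scatter of 1 point on each reading. Drawn straight to 40 h, the north reading gives an acid load of 0.167 M. Electrophile falls in the north run from 98.5% to 70.6%, so this straight line probably runs high, and a high load lowers the share reckoned next.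

The runs do not say how the acid divides between nucleophile and free base, but each protonated nucleophile holds one acid. Held [nucleophile] divided by itself plus the acid load gives 50.4%. This is the free-share floor, the share left free when protonated nucleophile takes the whole load. My own reckoning therefore puts the free share above that mark, as an estimate that carries the scatter of the north reading.

The forecast gives 42% reacted and 90% free, judging that “nucleophile is probably mostly free”, and it calls this a guess.

The flask gives 43.1% reacted and 54.7% free.

    electrophile + nucleophile → acid set free + product (k = 0.0570 /M/h)
    nucleophile + acid set free ⇌ protonated nucleophile, settled at all times (K = 1700 /M)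
    acid set free + free base ⇌ salt of the base, settled at all times (K = 89.0 /M)
    electrophile + product ⇌ idle adduct, settled at all times (K = 4.00 /M)
    gas ⇌ nucleophile, rate k5*(csat - [nucleophile]) (kL = 1.00 /h)
    2 free base → homo dimer (k = 0.00130 /M/h)

At 40.0 h the flask holds 0.136 M of protonated nucleophile, more than its 0.0253 M of salt of the base, and its free share stands just above the floor of 50.4%. The neighbour flask with 1.5 M of electrophile reaches 25.4% of product at 40.0 h, an acid load of 0.381 M, with [nucleophile] at 0.156 M. Its floor is 29.1%, and its free share is 32.8%.

(The runs were computed on assumed constants.)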